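The oak and elm flasks make a ratio to start from: elm took twice the partner of oak and read 1.56 times oak's product at 4.00 h, so product seems to follow the partner present, and you can reckon with the fraction of partner left, as for a pseudo-first-order loss.

| setting | oak | elm | delta | gamma |
|---|---|---|---|---|
| starting material | 0.80 M | 0.80 M | 0.80 M | 0.80 M |
| partner | 0.25 M (in portions, 4) | 0.50 M (in portions, 4) | 0.300 M | 0.560 M (in portions, 4) |
| free catalyst | 20 mM | 20 mM | 20 mM | 20 mM |
| impurity | 4.2 mM | 4.2 mM | 4.2 mM | 4.2 mM |
| remark | run made earlier; portions every 1.5 h | run made earlier; portions every 1.5 h | everything together at the start | the portions of partner follow each other after 1.5 h, the first at the start |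
| time |  |  | 6.0 h | 6.0 h |

| run | time / h | product / % |
|---|---|---|
| oak | 0.250 | 0 |
| oak | 0.667 | 1 |
| oak | 1.33 | 2 |
| oak | 2.00 | 4 |
| oak | 2.50 | 2 |
| oak | 3.00 | 3 |
| oak | 4.00 | 9 |
| elm | 0.667 | 0 |
| elm | 1.33 | 4 |
| elm | 2.00 | 5 |
| elm | 2.50 | 9 |
| elm | 3.00 | 7 |
| elm | 4.00 | 14 |

(standard deviation of a reading: 1.5 percentage points)



- the winner by amount of product, in percent of the starting material charged; "neither" if no more than 2 percentage points parts them (delta / gamma / neither)
- how much product is there at the end, in percent of the starting material charged: delta
- how much product is there at the end, in percent of the starting material charged: gamma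

By my own reckoning, dividing the product of both runs at that reading by the partner-hours charged until then, with partner loss ignored, gives 0.131 h⁻¹ for the loss constant, the share of the partner present that turns to product each hour. Delta's partner, all in from the start, should keep a fraction 45.6% of its charge, which makes 20.4% product. Gamma's portions, averaged over their shorter stays, should keep 62.7%, which makes 26.1%. Gamma should win because its charge is 1.87 times delta's, while delta turns only 1.46 times the fraction.

The forecast stands a little lower, at 19% (14% to 25%) for delta and 25% (19% to 31%) for gamma, with gamma ahead: “Gamma has more partner, and dosing does not hurt it, so gamma should win”.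

The flasks give 22.4% for delta and 27.9% for gamma, so gamma wins.

    starting material + free catalyst ⇌ catalyst intermediate A (K = 4.10 M⁻¹, k = 1100 M⁻¹ h⁻¹)
    partner + catalyst intermediate A ⇌ catalyst intermediate B (K = 0.850 M⁻¹, k = 47.0 M⁻¹ h⁻¹)
    catalyst intermediate B → free catalyst + product (k = 24.0 h⁻¹)
    free catalyst + impurity → spent catalyst (k = 9600 M⁻¹ h⁻¹)

Unbound partner ends at 40% in delta and 60% in gamma, against the reckoned 45.6% and 62.7%. The rule has no amount of partner in it, so it gives 62.7% again for a neighbour of gamma with 2.50 times the partner, which ends at 66%. Neither delta nor gamma has come to rest at 6.0 h. At 60.0 h the rule leaves 0.0386% of delta's partner and 0.0535% of gamma's, so product should reach the partner's charge over the starting material's, the partner being the limiting reagent: 37.5% in delta and 70.0% in gamma. Delta then holds 37.5% and gamma 69.9%.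

The readings were generated by integration for substances that don't exist, and the scatter is random.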